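**Retrosynthetic overview**
1. Manuifolin E ⇐ MOM removal ⇐ twofold aromatic Claisen rearrangement of the 7,4'-bis(prenyl) ether. Both aryl–C(CH3)2CH=CH2 bonds (C6 and C5') form in one operation.
2. Bis(prenyl) ether ⇐ TIPS→prenyl exchange on a (3R)-isoflavan, whose ring C ⇐ intramolecular Pd C–O coupling of an (R)-2-aryl-3-(2-bromoaryl)propan-1-ol.
3. That alcohol ⇐ ozonolysis/NaBH4 of a propenyl group ⇐ aromatic Claisen rearrangement of an (S,Z)-allyl aryl ether. This step forms C3–C1', frees 2'-OH and relays the C–O stereocentre to C3.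
4. (S,Z)-ether ⇐ Lindlar reduction ⇐ alkyne benzylation (ring A as a 2-bromobenzyl bromide) ⇐ Mitsunobu inversion of (R)-but-3-yn-2-ol with mono-TIPS resorcinol (ring B).
5. Ring order: rings A and B are bought as arenes. Ring C is the only ring made (step 9).

Assumption: the SMILES encodes (3R), and (R)-but-3-yn-2-ol (≥98% ee) is bought as the only source of chirality.
Abbreviations: TIPS = triisopropylsilyl, MOM = methoxymethyl, prenyl = 3-methylbut-2-enyl.

**Step 1**
Reactants: 1 resorcinol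
Product: 2 3-(triisopropylsilyloxy)phenol
Conditions: TIPSCl (1 equiv), 1 (3 equiv), imidazole, DMF, 0 °C → rt
Reagents that add atoms: triisopropylsilyl chloride, CC(C)[Si](Cl)(C(C)C)C(C)C
Why: O-silylation with excess diol favours the mono-ether, and the unreacted resorcinol washes out with water.

**Step 2**
Reactants: 2 3-(triisopropylsilyloxy)phenol; 3 (R)-but-3-yn-2-ol
Product: 4 (S)-[3-(but-3-yn-2-yloxy)phenoxy]triisopropylsilane
Conditions: PPh3, DIAD, THF, 0 °C → rt
Reagents that add atoms: none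
Why: In this Mitsunobu reaction the phenoxide displaces the oxyphosphonium group of the secondary propargylic alcohol by clean SN2, which inverts (R) to (S).

**Step 3**
Reactants: 5 3-bromo-4-methylphenol
Product: 6 (3-bromo-4-methylphenoxy)triisopropylsilane
Conditions: TIPSCl, imidazole, DMF, rt
Reagents that add atoms: triisopropylsilyl chloride, CC(C)[Si](Cl)(C(C)C)C(C)C
Why: This is a standard phenol silylation, and the bulky silyl ether also tempers ring reactivity for the next step.

**Step 4**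
Reactants: 6 (3-bromo-4-methylphenoxy)triisopropylsilane
Product: 7 [3-bromo-4-(bromomethyl)phenoxy]triisopropylsilane
Conditions: NBS, AIBN (cat.), PhCF3, reflux
Reagents that add atoms: N-bromosuccinimide, O=C1CCC(=O)N1Br
Why: Wohl–Ziegler radical bromination in a non-polar medium takes the only benzylic C–H position and leaves the ring alone.

**Step 5**
Reactants: 4 (S)-[3-(but-3-yn-2-yloxy)phenoxy]triisopropylsilane; 7 [3-bromo-4-(bromomethyl)phenoxy]triisopropylsilane
Product: 9 (S)-{3-bromo-4-[4-(3-triisopropylsilyloxyphenoxy)pent-2-yn-1-yl]phenoxy}triisopropylsilane, via alkynylmagnesium bromide 8 (not isolated)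
Conditions: EtMgBr, THF, 0 → 40 °C; then CuBr·SMe2 (10 mol %), 7, 50 °C
Reagents that add atoms: none
Why: Cu(I)-catalysed sp–sp3 coupling of an alkynyl Grignard reagent with a benzylic bromide, in which only the terminal C–H is deprotonated, so the ether stereocentre and the aryl bromide are untouched.

**Step 6**
Reactants: 9 the (S)-alkyne
Product: 10 (S,Z)-{3-bromo-4-[4-(3-triisopropylsilyloxyphenoxy)pent-2-en-1-yl]phenoxy}triisopropylsilane
Conditions: H2 (1 atm), Lindlar catalyst, quinoline, EtOAc, rt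
Reagents that add atoms: none
Why: Lindlar semihydrogenation adds H2 syn to give the Z-alkene and spares both the aryl bromide and the allylic C–O bond.

**Step 7**
Reactants: 10 the (S,Z)-allyl aryl ether
Product: 12 {3-bromo-4-[(2S,3E)-2-(2-methoxymethoxy-4-triisopropylsilyloxyphenyl)pent-3-en-1-yl]phenoxy}triisopropylsilane, via Claisen phenol 11 (not isolated)
Conditions: Eu(fod)3 (10 mol %), CHCl3, 60 °C; then i-Pr2NEt, MOMCl, 0 °C → rt (one pot)
Reagents that add atoms: chloromethyl methyl ether, COCCl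
Why: In this Lewis-acid-accelerated aromatic Claisen rearrangement the [3,3] shift is suprafacial on the allyl unit and A(1,3) strain in the Z-alkene forces the carbinol methyl outward, so the C–O stereocentre is relayed to the new benzylic centre (S here, the future 3R) at the open position para to OTIPS, and the freed phenol is capped in situ as its MOM ether.

**Step 8**
Reactants: 12 the (2S,3E)-alkene
Product: 14 (R)-3-(2-bromo-4-triisopropylsilyloxyphenyl)-2-(2-methoxymethoxy-4-triisopropylsilyloxyphenyl)propan-1-ol, via aldehyde 13 (not isolated)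
Conditions: O3, CH2Cl2/MeOH, −78 °C (Sudan III end point); then NaBH4, −78 → 0 °C
Reagents that add atoms: ozone, [O-][O+]=O
Why: Ozonolysis with reductive work-up reduces the α-aryl aldehyde cold before it can enolise, so the geometry is kept and the descriptor becomes R only because CH2OH now outranks the aryl group.

**Step 9**
Reactants: 14 the (R)-bromo alcohol
Product: 15 (3R)-3-(2-methoxymethoxy-4-triisopropylsilyloxyphenyl)-7-(triisopropylsilyloxy)chroman
Conditions: Pd(OAc)2 (5 mol %), 2-(di-tert-butylphosphino)-1,1'-binaphthyl (6 mol %), Cs2CO3, PhMe, 70 °C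
Reagents that add atoms: none
Why: Intramolecular Buchwald–Hartwig C–O coupling closes the six-membered ring C, with the bulky ligand favouring reductive elimination over β-hydride elimination, the 2'-oxygen blocked, and C3 not involved.

**Step 10**
Reactants: 15 the bis-TIPS isoflavan; 16 prenyl bromide (1-bromo-3-methylbut-2-ene)
Product: 18 (3R)-3-[2-methoxymethoxy-4-(3-methylbut-2-enyloxy)phenyl]-7-(3-methylbut-2-enyloxy)chroman, via diphenol 17 (not isolated)
Conditions: TBAF (2.2 equiv), THF, 0 °C; then 16 (3 equiv), rt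
Reagents that add atoms: none
Why: Fluoride desilylation gives the two tetrabutylammonium phenoxides, which undergo Williamson O-alkylation in the same flask while 2'-O stays masked as MOM.

**Step 11**
Reactants: 18 the bis(prenyl) ether
Product: 21 (3R)-6-(2-methylbut-3-en-2-yl)-3-[4-hydroxy-2-methoxymethoxy-5-(2-methylbut-3-en-2-yl)phenyl]chroman-7-ol, via ring-A mono-Claisen phenol 19 (not isolated), via ring-B mono-Claisen phenol 20 (not isolated)
Conditions: PhNEt2, 200 °C, sealed tube, Ar, 2–3 h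
Reagents that add atoms: none
Why: In this twofold aromatic Claisen rearrangement each prenyl ether inverts through a [3,3] shift into an ortho 1,1-dimethylallyl group, and the new quaternary carbon goes to the open C6 and C5' (each para to the other ring oxygen) rather than to C8 and C3', which are flanked by two oxygens.

**Step 12**
Reactants: 21 2'-O-MOM manuifolin E
Product: 22 manuifolin E, (3R)-7,2',4'-trihydroxy-6,5'-bis(1,1-dimethylallyl)isoflavan
Conditions: HCl (cat.), MeOH, 45 °C
Reagents that add atoms: none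
Why: Acid-catalysed acetal methanolysis is safe here because the monosubstituted neopentyl-type vinyl groups would give only secondary cations and so do not cyclise onto the phenols under mild acid.

**Compound list**
1 | resorcinol | Oc1cccc(O)c1 | starting material
2 | 3-(triisopropylsilyloxy)phenol | Oc1cccc(O[Si](C(C)C)(C(C)C)C(C)C)c1 | intermediate
3 | (R)-but-3-yn-2-ol | C[C@@H](O)C#C | starting material
4 | (S)-[3-(but-3-yn-2-yloxy)phenoxy]triisopropylsilane | C[C@H](Oc1cccc(O[Si](C(C)C)(C(C)C)C(C)C)c1)C#C | intermediate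
5 | 3-bromo-4-methylphenol | Cc1ccc(O)cc1Br | starting material
6 | (3-bromo-4-methylphenoxy)triisopropylsilane | Cc1ccc(O[Si](C(C)C)(C(C)C)C(C)C)cc1Br | intermediate
7 | [3-bromo-4-(bromomethyl)phenoxy]triisopropylsilane | BrCc1ccc(O[Si](C(C)C)(C(C)C)C(C)C)cc1Br | intermediate
8 | bromomagnesium acetylide of 4 (S) | C[C@H](Oc1cccc(O[Si](C(C)C)(C(C)C)C(C)C)c1)C#C[Mg]Br | intermediate
9 | (S)-{3-bromo-4-[4-(3-triisopropylsilyloxyphenoxy)pent-2-yn-1-yl]phenoxy}triisopropylsilane | C[C@H](Oc1cccc(O[Si](C(C)C)(C(C)C)C(C)C)c1)C#CCc1ccc(O[Si](C(C)C)(C(C)C)C(C)C)cc1Br | intermediate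
10 | (S,Z)-{3-bromo-4-[4-(3-triisopropylsilyloxyphenoxy)pent-2-en-1-yl]phenoxy}triisopropylsilane | C[C@H](Oc1cccc(O[Si](C(C)C)(C(C)C)C(C)C)c1)/C=C\Cc1ccc(O[Si](C(C)C)(C(C)C)C(C)C)cc1Br | intermediate
11 | 2-[(2S,3E)-1-(2-bromo-4-triisopropylsilyloxyphenyl)pent-3-en-2-yl]-5-(triisopropylsilyloxy)phenol | C/C=C/[C@@H](c1ccc(O[Si](C(C)C)(C(C)C)C(C)C)cc1O)Cc1ccc(O[Si](C(C)C)(C(C)C)C(C)C)cc1Br | intermediate
12 | MOM ether of 11 (2S,3E) | C/C=C/[C@@H](c1ccc(O[Si](C(C)C)(C(C)C)C(C)C)cc1OCOC)Cc1ccc(O[Si](C(C)C)(C(C)C)C(C)C)cc1Br | intermediate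
13 | (R)-3-(2-bromo-4-triisopropylsilyloxyphenyl)-2-(2-methoxymethoxy-4-triisopropylsilyloxyphenyl)propanal | O=C[C@@H](c1ccc(O[Si](C(C)C)(C(C)C)C(C)C)cc1OCOC)Cc1ccc(O[Si](C(C)C)(C(C)C)C(C)C)cc1Br | intermediate
14 | (R)-3-(2-bromo-4-triisopropylsilyloxyphenyl)-2-(2-methoxymethoxy-4-triisopropylsilyloxyphenyl)propan-1-ol | OC[C@@H](c1ccc(O[Si](C(C)C)(C(C)C)C(C)C)cc1OCOC)Cc1ccc(O[Si](C(C)C)(C(C)C)C(C)C)cc1Br | intermediate
15 | (3R)-3-(2-methoxymethoxy-4-triisopropylsilyloxyphenyl)-7-(triisopropylsilyloxy)chroman | CC(C)[Si](Oc1ccc2c(c1)OC[C@@H](c1ccc(O[Si](C(C)C)(C(C)C)C(C)C)cc1OCOC)C2)(C(C)C)C(C)C | intermediate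
16 | prenyl bromide | CC(C)=CCBr | starting material
17 | (3R)-3-(4-hydroxy-2-methoxymethoxyphenyl)chroman-7-ol (present as its bis-tetrabutylammonium phenoxide) | Oc1ccc2c(c1)OC[C@@H](c1ccc(O)cc1OCOC)C2 | intermediate
18 | (3R)-3-[2-methoxymethoxy-4-(prenyloxy)phenyl]-7-(prenyloxy)chroman | CC(C)=CCOc1ccc2c(c1)OC[C@@H](c1ccc(OCC=C(C)C)cc1OCOC)C2 | intermediate
19 | (3R)-6-(1,1-dimethylallyl)-3-[2-methoxymethoxy-4-(prenyloxy)phenyl]chroman-7-ol | C=CC(C)(C)c1cc2c(cc1O)OC[C@@H](c1ccc(OCC=C(C)C)cc1OCOC)C2 | intermediate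
20 | 2-(1,1-dimethylallyl)-5-methoxymethoxy-4-[(3R)-7-(prenyloxy)chroman-3-yl]phenol | CC(C)=CCOc1ccc2c(c1)OC[C@@H](c1cc(C(C)(C)C=C)c(O)cc1OCOC)C2 | intermediate
21 | 2'-O-MOM manuifolin E (3R) | C=CC(C)(C)c1cc2c(cc1O)OC[C@@H](c1cc(C(C)(C)C=C)c(O)cc1OCOC)C2 | intermediate
22 | manuifolin E (3R) | C=CC(C)(C)c1cc2c(cc1O)OC[C@@H](c1cc(C(C)(C)C=C)c(O)cc1O)C2 | target

**Totals**
- Total step count: 12.
- Longest linear sequence: 10 steps, either 1 → 22 through steps 1, 2, 5–12 or 5 → 22 through steps 3–12.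

**Three steps most likely to fail, in route order**

*Step 7.* The risks are migration to the position between the two ring-B oxygens, partial ionisation with loss of ee, and abnormal-Claisen isomerisation to the styrene. The fallback makes the C3–C1' bond by anti-SN2' allylic arylation and still takes its chirality from 3. It sets out from 3 and 7.
- Doubly magnesiated 3 (2 EtMgBr, cat. CuBr·SMe2) is benzylated with 7 to give (R)-5-[2-bromo-4-(triisopropylsilyloxy)phenyl]pent-3-yn-2-ol F1.
- Lindlar reduction gives (R,Z)-5-[2-bromo-4-(triisopropylsilyloxy)phenyl]pent-3-en-2-ol F2.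
- Picolinic acid, DCC and DMAP then give the (R,Z)-allylic picolinate F3.
- In parallel, commercial 4-bromoresorcinol is silylated at its unhindered hydroxyl to 2-bromo-5-(triisopropylsilyloxy)phenol F4.
- F4 is protected with MOMCl to 1-bromo-2-(methoxymethoxy)-4-(triisopropylsilyloxy)benzene F5, and Mg turns this into the arylmagnesium bromide F6.
- F6 with CuBr·SMe2 (THF, −40 → 0 °C) attacks the alkene terminus anti to the picolinate. With the methyl held outward by the Z-alkene, this puts the aryl group on the same face as the Claisen route does.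
- The sequence comes back to the route at 12.

*Step 9.* The risks are β-hydride elimination with hydrodebromination, and silyl transfer to the alkoxide. The fallback forms the O1–C2 bond by SN2 at carbon instead of at the arene. It sets out from 14.
- Miyaura borylation (B2pin2, PdCl2(dppf), KOAc, dioxane, 80 °C) gives the (R)-aryl pinacol boronate F7.
- NaBO3·4H2O in THF/H2O oxidises F7 to the (R)-2-hydroxyaryl propanol F8.
- An intramolecular Mitsunobu reaction (PPh3, DIAD, THF) closes the chroman, and only the ring-A phenol is free to react.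
- The sequence comes back to the route at 15.

*Step 11.* The risks are attack at C8 or C3', abnormal Claisen rearrangement to 1,2-dimethylallyl groups, and cyclisation of the ortho-allyl phenols to dihydrobenzofurans. The fallback installs the two groups by cross-coupling. It sets out from 15.
- NBS (2 equiv, MeCN, 0 °C) brominates para to O1 and para to 2'-OMOM to give the (3R)-6,5'-dibromide F9.
- A ligand-controlled, γ-selective Pd Suzuki–Miyaura coupling with 3-methylbut-2-enylboronic acid pinacol ester (K3PO4, THF/H2O) gives the (3R)-6,5'-bis(1,1-dimethylallyl) bis-TIPS ether F10.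
- TBAF removes both silyl groups.
- The sequence comes back to the route at 21.

**Further compounds**
F1 | step 7 | (R)-5-[2-bromo-4-(triisopropylsilyloxy)phenyl]pent-3-yn-2-ol | C[C@@H](O)C#CCc1ccc(O[Si](C(C)C)(C(C)C)C(C)C)cc1Br
F2 | step 7 | (R,Z)-5-[2-bromo-4-(triisopropylsilyloxy)phenyl]pent-3-en-2-ol | C[C@@H](O)/C=C\Cc1ccc(O[Si](C(C)C)(C(C)C)C(C)C)cc1Br
F3 | step 7 | (R,Z)-5-[2-bromo-4-(triisopropylsilyloxy)phenyl]pent-3-en-2-yl picolinate | C[C@@H](OC(=O)c1ccccn1)/C=C\Cc1ccc(O[Si](C(C)C)(C(C)C)C(C)C)cc1Br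
F4 | step 7 | 2-bromo-5-(triisopropylsilyloxy)phenol | Oc1cc(O[Si](C(C)C)(C(C)C)C(C)C)ccc1Br
F5 | step 7 | 1-bromo-2-(methoxymethoxy)-4-(triisopropylsilyloxy)benzene | COCOc1cc(O[Si](C(C)C)(C(C)C)C(C)C)ccc1Br
F6 | step 7 | [2-(methoxymethoxy)-4-(triisopropylsilyloxy)phenyl]magnesium bromide | COCOc1cc(O[Si](C(C)C)(C(C)C)C(C)C)ccc1[Mg]Br
F7 | step 9 | (R)-2-(2-methoxymethoxy-4-triisopropylsilyloxyphenyl)-3-[2-(pinacolboryl)-4-triisopropylsilyloxyphenyl]propan-1-ol | OC[C@@H](c1ccc(O[Si](C(C)C)(C(C)C)C(C)C)cc1OCOC)Cc1ccc(O[Si](C(C)C)(C(C)C)C(C)C)cc1B2OC(C)(C)C(C)(C)O2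
F8 | step 9 | (R)-2-[3-hydroxy-2-(2-methoxymethoxy-4-triisopropylsilyloxyphenyl)propyl]-5-(triisopropylsilyloxy)phenol | OC[C@@H](c1ccc(O[Si](C(C)C)(C(C)C)C(C)C)cc1OCOC)Cc1ccc(O[Si](C(C)C)(C(C)C)C(C)C)cc1O
F9 | step 11 | (3R)-6-bromo-3-(5-bromo-2-methoxymethoxy-4-triisopropylsilyloxyphenyl)-7-(triisopropylsilyloxy)chroman | Brc1cc2c(cc1O[Si](C(C)C)(C(C)C)C(C)C)OC[C@@H](c1cc(Br)c(O[Si](C(C)C)(C(C)C)C(C)C)cc1OCOC)C2
F10 | step 11 | (3R)-6-(1,1-dimethylallyl)-3-[5-(1,1-dimethylallyl)-2-methoxymethoxy-4-triisopropylsilyloxyphenyl]-7-(triisopropylsilyloxy)chroman | C=CC(C)(C)c1cc2c(cc1O[Si](C(C)C)(C(C)C)C(C)C)OC[C@@H](c1cc(C(C)(C)C=C)c(O[Si](C(C)C)(C(C)C)C(C)C)cc1OCOC)C2
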